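All runs were generated by integration from invented constants; noise was put on by code.

The single product is an intermediate, so its timing is what to watch: in the alder run it reads 45% at 10.0 h but 17% at 48.0 h, while the bis adduct climbs to 72%.

| flask | starting material | reagent | remark | time |
|---|---|---|---|---|
| larch | 0.50 M | 1.2 M | run made earlier |  |
| alder | 0.50 M | 2.6 M | run made earlier |  |
| Thursday's | 0.50 M | 1.00 M |  | 50 h |
| Wednesday's | 0.50 M | 2.00 M |  | 50 h |

- larch (time / h: single product / %, bis adduct / %): 4.00: 16, 0; 6.00: 25, 2; 12.0: 31, 5; 20.0: 40, 13; 30.0: 46, 25; 48.0: 44, 31
- alder (time / h: single product / %, bis adduct / %): 3.00: 29, 1; 10.0: 45, 14; 20.0: 44, 36; 25.0: 35, 47; 40.0: 24, 64; 48.0: 17, 72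

(standard deviation of a reading: 2 percentage points)

- the numbers in the tables scatter by 2 percentage points (one standard deviation)

- which of these holds the largest part of the starting material at the end of Thursday's (starting material / bis adduct / single product)
- which of these holds the largest part of the starting material at the end of Wednesday's (starting material / bis adduct / single product)
- amount of single product at the end of Wednesday's, in percent of the starting material charged

The starting material matches in these flasks, so we compare them by reagent. If both steps are first order in reagent and the reagent stays near its charge (the pseudo-first-order reckoning), then with the starting material held fixed, time counts in proportion to the reagent charged. One hour of Wednesday's is then worth 0.769 alder hours, and this ratio of reagent charges is our clock factor.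

But the rule needs testing. Larch's last reading maps to 22.2 h of alder, where alder interpolates to 40.1% single product against larch's 44%. So the flask with less reagent may stand somewhat higher than its mapped reading.

Wednesday's end maps to 38.5 h of alder, which gives us 25.1% single product, probably low, and 62.3% bis adduct.

The forecast names single product for Thursday's and bis adduct for Wednesday's, with 28% single product (21% to 35%), above our figure. Its ground: “I therefore lean on interpolation rather than the pure model”.

Wednesday's ends at 28.6% single product, with 60.8% bis adduct, and Thursday's holds 42.9% single product, so the forecast stands. In Wednesday's, each step taken net, single product is made 2.38 times faster than it is used up at 7.51 h, but at the asked time it is made at only 0.277 of the rate at which it is used up. Our figure from the clock factor 0.769 lies 3.5 percentage points below the flask, on the side the larch test showed.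

    starting material + reagent → single product + released group (k = 0.0604 L mol⁻¹ h⁻¹)
    reagent + single product → bis adduct + released group (k = 0.0222 L mol⁻¹ h⁻¹)
    2 starting material → self-condensation product (k = 0.0199 L mol⁻¹ h⁻¹)
    starting material ⇌ dormant form (K = 0.460, k = 0.164 h⁻¹)

For Wednesday's read at 30 h, the factor gives 23.1 h of alder and 38.5% single product. The flask gives 40.7%.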